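**Plan**
1. Eudesmane numbering is used. Ring A is C1–C2–C3=C4–C5–C10 and ring B is C5–C6–C7–C8–C9–C10. C14 is the angular CH3 on C10, C15 is the OCH2 on C4, and C11(=C13)–C12O2Me is the acrylate on C7.
2. Cuts, in order: ArO–Si (last step); C1–C2 and C5–C10 together (retro-[4+2] of ring A, which opens both rings to one chain); C4–C15 (dienyl bromide plus a zinc reagent carrying the whole CH2–O–coumarate); then C3–C4, C4=C5 and C1=C10, back to the keto aldehyde made by opening the ring olefin of a limonene-derived acrylate.
3. Enabling feature: C3=C4 is the only olefin of the decalin, and its cyclohexene (ring A) shares the C5–C10 edge with ring B. The bicycle is therefore the adduct of the 1,7,9-decatriene C2=C3–C4=C5 / C1=C10 tied by C6–C9. C4, which bears C15, is the internal diene carbon next to the tether, so it is an sp2 C–Br site in the open chain.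
4. Forward: the chain is built linearly with no ring, the two halves are joined at C4–C15, and the same batch is heated so that rings A and B close together.
5. Stereochemistry: C7 is bought with (R)-limonene. C5 and C10 are relayed from it in the cycloaddition (chair tether, C7 group equatorial, E-diene, methyl-endo/tether-exo giving trans fusion). The coumarate E-olefin is bought, and the Z-bromodiene geometry comes from trans-selective mono-coupling of a 1,1-dibromo-olefin.

Key step: step 12

Remark: commercial (R)-(+)-limonene of high enantiomeric purity is assumed. Its stereocentre becomes C7, and no bond to it is broken anywhere in the route.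

**Route**

Step 1
Reactants: 1 (R)-(+)-limonene
Product: 4 (R)-2-(4-methylcyclohex-3-en-1-yl)prop-2-en-1-ol, via allyllithium 2 (not isolated), via dimethyl allylboronate 3 (not isolated)
Conditions: n-BuLi, TMEDA, hexane, 23 °C; B(OMe)3, THF, −78 to 23 °C; H2O2, aq NaOH, 0 °C
Reagents that add atoms: hydrogen peroxide OO
Why: Kinetic allylic lithiation with n-BuLi·TMEDA takes the isopropenyl methyl group of limonene, and the 2-substituted allyl anion (both termini equivalent) is borylated and oxidised (lithiation–borylation–oxidation) without touching the ring stereocentre.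

Step 2
Reactants: 4 (R)-2-(4-methylcyclohex-3-en-1-yl)prop-2-en-1-ol
Product: 5 (R)-2-(4-methylcyclohex-3-en-1-yl)prop-2-enal
Conditions: activated MnO2, CH2Cl2, 23 °C
Reagents that add atoms: none
Why: MnO2 oxidation is selective for the primary allylic alcohol and should stop at the enal, leaving both olefins intact.

Step 3
Reactants: 5 (R)-2-(4-methylcyclohex-3-en-1-yl)prop-2-enal
Product: 6 (R)-2-(4-methylcyclohex-3-en-1-yl)prop-2-enoic acid
Conditions: NaClO2, NaH2PO4, 2-methyl-2-butene, t-BuOH/H2O, 0 to 23 °C
Reagents that add atoms: sodium chlorite [Na+].[O-]Cl=O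
Why: Pinnick oxidation converts α-methylene aldehydes to acrylic acids under near-neutral conditions, and the excess scavenger olefin shields the ring olefin from hypochlorite.

Step 4
Reactants: 6 (R)-2-(4-methylcyclohex-3-en-1-yl)prop-2-enoic acid
Product: 7 methyl (R)-2-(4-methylcyclohex-3-en-1-yl)prop-2-enoate
Conditions: MeI, K2CO3, DMF, 23 °C
Reagents that add atoms: iodomethane CI
Why: SN2 O-alkylation of the carboxylate with a base too weak to deconjugate or isomerise the acrylate.

Step 5
Reactants: 7 methyl (R)-2-(4-methylcyclohex-3-en-1-yl)prop-2-enoate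
Product: 9 methyl (3R)-2-methylidene-6-oxo-3-(2-oxoethyl)heptanoate, via secondary ozonide 8 (not isolated)
Conditions: O3 (1 equiv, Sudan III end point), CH2Cl2, −78 °C; Me2S, −78 to 23 °C
Reagents that add atoms: ozone [O-][O+]=O
Why: In this chemoselective ozonolysis (Criegee mechanism, reductive work-up) the electron-rich trisubstituted ring olefin is consumed well before the ester-conjugated 1,1-disubstituted olefin, which unrolls the ring into the C5 aldehyde/C10 methyl ketone chain.

Step 6
Reactants: 9 methyl (3R)-2-methylidene-6-oxo-3-(2-oxoethyl)heptanoate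
Product: 10 methyl (3R)-3-(3,3-dibromoprop-2-en-1-yl)-2-methylidene-6-oxoheptanoate
Conditions: CBr4, PPh3, CH2Cl2, 0 °C
Reagents that add atoms: tetrabromomethane BrC(Br)(Br)Br
Why: In the Ramirez dibromo-olefination (first stage of the Corey–Fuchs sequence) Ph3P=CBr2 reacts with the aldehyde far faster than with the methyl ketone and so adds C4 chemoselectively.

Step 7
Reactants: 10 methyl (3R)-3-(3,3-dibromoprop-2-en-1-yl)-2-methylidene-6-oxoheptanoate
Product: 11 methyl (3R)-3-(3,3-dibromoprop-2-en-1-yl)-6-methyl-2-methylidenehept-6-enoate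
Conditions: Zn, CH2Br2, TiCl4, THF/CH2Cl2, 0 to 23 °C
Reagents that add atoms: dibromomethane BrCBr
Why: The non-basic Zn/Ti gem-dimetallic reagent of the Takai–Lombardo methylenation attacks ketones much faster than esters and should leave the acrylate, the sp2 C–Br bonds and C7 untouched while installing C1.

Step 8
Reactants: 11 methyl (3R)-3-(3,3-dibromoprop-2-en-1-yl)-6-methyl-2-methylidenehept-6-enoate
Product: 12 methyl (3R)-3-[(2Z)-3-bromopenta-2,4-dien-1-yl]-6-methyl-2-methylidenehept-6-enoate
Conditions: Bu3SnCH=CH2, Pd2(dba)3 (cat.), P(2-furyl)3 (cat.), PhMe, 80–100 °C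
Reagents that add atoms: tributyl(vinyl)stannane C=C[Sn](CCCC)(CCCC)CCCC
Why: In this trans-selective Stille mono-coupling of a 1,1-dibromo-olefin, Pd(0) inserts into the less hindered C–Br bond trans to the alkyl chain, so the vinyl group (C3=C2) ends trans to C6 and the remaining bromine cis to it (Z).

Step 9
Reactants: 13 (E)-4-hydroxycinnamic acid (p-coumaric acid)
Product: 15 (E)-3-(4-{[tert-butyl(dimethyl)silyl]oxy}phenyl)prop-2-enoic acid, via bis-silylated coumarate 14 (not isolated)
Conditions: TBSCl, imidazole, DMF, 23 °C; then AcOH/THF/H2O, 23 °C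
Reagents that add atoms: tert-butyldimethylsilyl chloride CC(C)(C)[Si](C)(C)Cl
Why: Exhaustive silylation followed by mild hydrolysis exploits the much greater lability of the silyl ester compared with the aryl silyl ether.

Step 10
Reactants: 15 (E)-3-(4-{[tert-butyl(dimethyl)silyl]oxy}phenyl)prop-2-enoic acid
Product: 16 chloromethyl (E)-3-(4-{[tert-butyl(dimethyl)silyl]oxy}phenyl)prop-2-enoate
Conditions: ClCH2OSO2Cl, NaHCO3, n-Bu4NHSO4 (cat.), CH2Cl2/H2O, 0 to 23 °C
Reagents that add atoms: chloromethyl chlorosulfate ClCOS(=O)(=O)Cl
Why: Under phase-transfer O-alkylation the carboxylate displaces chlorosulfate, by far the better leaving group, so the C–Cl bond is kept.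

Step 11
Reactants: 16 chloromethyl (E)-3-(4-{[tert-butyl(dimethyl)silyl]oxy}phenyl)prop-2-enoate
Product: 17 iodomethyl (E)-3-(4-{[tert-butyl(dimethyl)silyl]oxy}phenyl)prop-2-enoate
Conditions: NaI, acetone, 23 °C, dark
Reagents that add atoms: sodium iodide [Na+].[I-]
Why: Finkelstein exchange at the activated acyloxymethyl carbon is driven by precipitation of NaCl.

Step 12
Reactants: 12 methyl (3R)-3-[(2Z)-3-bromopenta-2,4-dien-1-yl]-6-methyl-2-methylidenehept-6-enoate; 17 iodomethyl (E)-3-(4-{[tert-butyl(dimethyl)silyl]oxy}phenyl)prop-2-enoate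
Product: 20 methyl 2-[(2R,4aR,8aR)-8-({[(2E)-3-(4-{[tert-butyl(dimethyl)silyl]oxy}phenyl)prop-2-enoyl]oxy}methyl)-4a-methyl-1,2,3,4,4a,5,6,8a-octahydronaphthalen-2-yl]prop-2-enoate (O-TBS target), via acyloxymethylzinc iodide 18 (not isolated), via open-chain coupled tetraene 19 (not isolated)
Conditions: 17, Zn dust (TMSCl/BrCH2CH2Br-activated), LiCl, THF, 20 °C; add to 12, Pd(Pt-Bu3)2 (5 mol %), THF, 23 °C; Florisil plug, solvent switch to PhMe (2 mM), BHT (cat.), 205 °C, sealed vessel
Reagents that add atoms: none
Why: Zinc inserts into the C–I bond of 17 to give the carbonyl-chelated, β-hydrogen-free zinc reagent 18, which enters a Negishi cycle with 12 (oxidative addition of Pd(0) into C4–Br, transmetalation, reductive elimination) and forms C4–C15 with retention of the Z geometry, a bulky electron-rich monophosphine being the established remedy against geometric scrambling of 2-pallada-1,3-dienes. The coupled chain 19 is a 1,7,9-decatriene (diene C2=C3–C4=C5, dienophile C1=C10, tether C6–C9) that on heating undergoes a concerted suprafacial type-1 intramolecular Diels–Alder reaction; the closest known reaction types are cross-coupling/Diels–Alder domino sequences and the thermal cyclisation of 2-alkyl-1,3-dienes onto isopropenyl-type dienophiles that gives the selinane skeleton. Ring A closes as the new cyclohexene through C1–C2 and C5–C10 in the fused mode, and ring B closes in the same event as the tether ring through C5–C10 in a chair-like array. C5 and C10 are fixed relative to each other by the E-diene (C6 trans to C3) and the tether-exo/methyl-endo transition state, which gives the trans fusion (5-H anti to the 10-methyl group), while the CH2O group just placed on C4, cis to C6, holds the diene s-cis and raises allylic 1,3-strain in the cis-fused alternative. Both centres are fixed relative to C7 because the acrylate-bearing substituent takes the equatorial site of the chair tether, so that 7R relays to 5R and 10R. The step needs periselectivity for the isolated C1=C10 olefin over the acrylate and cinnamate olefins, which is secured because the acrylate hangs only two atoms from C5 and the cinnamate sits on an s-trans ester at the internal diene carbon, so neither reaches a fused transition state, while high dilution and a radical inhibitor hold back their bimolecular reactions.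

Step 13
Reactants: 20 O-TBS target
Product: 21 methyl 2-[(2R,4aR,8aR)-8-({[(2E)-3-(4-hydroxyphenyl)prop-2-enoyl]oxy}methyl)-4a-methyl-1,2,3,4,4a,5,6,8a-octahydronaphthalen-2-yl]prop-2-enoate (target)
Conditions: TBAF, AcOH, THF, 0 °C
Reagents that add atoms: none
Why: Fluoride cleaves the aryl silyl ether, and the acetic acid buffer keeps fluoride and the liberated phenoxide from attacking either ester or adding to the acrylate.

**Compound list**
1 | (R)-(+)-limonene | CC1=CC[C@@H](CC1)C(C)=C | starting material
2 | (R)-[2-(4-methylcyclohex-3-en-1-yl)prop-2-en-1-yl]lithium | CC1=CC[C@@H](CC1)C(=C)C[Li] | intermediate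
3 | dimethyl (R)-[2-(4-methylcyclohex-3-en-1-yl)prop-2-en-1-yl]boronate | CC1=CC[C@@H](CC1)C(=C)CB(OC)OC | intermediate
4 | (R)-2-(4-methylcyclohex-3-en-1-yl)prop-2-en-1-ol | CC1=CC[C@@H](CC1)C(=C)CO | intermediate
5 | (R)-2-(4-methylcyclohex-3-en-1-yl)prop-2-enal | CC1=CC[C@@H](CC1)C(=C)C=O | intermediate
6 | (R)-2-(4-methylcyclohex-3-en-1-yl)prop-2-enoic acid | CC1=CC[C@@H](CC1)C(=C)C(=O)O | intermediate
7 | methyl (R)-2-(4-methylcyclohex-3-en-1-yl)prop-2-enoate | CC1=CC[C@@H](CC1)C(=C)C(=O)OC | intermediate
8 | secondary ozonide (1,2,4-trioxolane) of the ring olefin of 7, new centres undefined | CC12CC[C@H](CC(OO1)O2)C(=C)C(=O)OC | intermediate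
9 | methyl (3R)-2-methylidene-6-oxo-3-(2-oxoethyl)heptanoate | O=CC[C@@H](CCC(C)=O)C(=C)C(=O)OC | intermediate
10 | methyl (3R)-3-(3,3-dibromoprop-2-en-1-yl)-2-methylidene-6-oxoheptanoate | BrC(Br)=CC[C@@H](CCC(C)=O)C(=C)C(=O)OC | intermediate
11 | methyl (3R)-3-(3,3-dibromoprop-2-en-1-yl)-6-methyl-2-methylidenehept-6-enoate | BrC(Br)=CC[C@@H](CCC(C)=C)C(=C)C(=O)OC | intermediate
12 | methyl (3R)-3-[(2Z)-3-bromopenta-2,4-dien-1-yl]-6-methyl-2-methylidenehept-6-enoate | C=C/C(Br)=C/C[C@@H](CCC(C)=C)C(=C)C(=O)OC | intermediate
13 | (E)-4-hydroxycinnamic acid (p-coumaric acid) | OC(=O)/C=C/c1ccc(O)cc1 | starting material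
14 | tert-butyldimethylsilyl (E)-3-(4-{[tert-butyl(dimethyl)silyl]oxy}phenyl)prop-2-enoate | CC(C)(C)[Si](C)(C)OC(=O)/C=C/c1ccc(O[Si](C)(C)C(C)(C)C)cc1 | intermediate
15 | (E)-3-(4-{[tert-butyl(dimethyl)silyl]oxy}phenyl)prop-2-enoic acid | OC(=O)/C=C/c1ccc(O[Si](C)(C)C(C)(C)C)cc1 | intermediate
16 | chloromethyl (E)-3-(4-{[tert-butyl(dimethyl)silyl]oxy}phenyl)prop-2-enoate | ClCOC(=O)/C=C/c1ccc(O[Si](C)(C)C(C)(C)C)cc1 | intermediate
17 | iodomethyl (E)-3-(4-{[tert-butyl(dimethyl)silyl]oxy}phenyl)prop-2-enoate | ICOC(=O)/C=C/c1ccc(O[Si](C)(C)C(C)(C)C)cc1 | intermediate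
18 | ({[(E)-3-(4-{[tert-butyl(dimethyl)silyl]oxy}phenyl)prop-2-enoyl]oxy}methyl)zinc iodide | I[Zn]COC(=O)/C=C/c1ccc(O[Si](C)(C)C(C)(C)C)cc1 | intermediate
19 | methyl (3R)-3-[(2Z)-3-({[(2E)-3-(4-{[tert-butyl(dimethyl)silyl]oxy}phenyl)prop-2-enoyl]oxy}methyl)penta-2,4-dien-1-yl]-6-methyl-2-methylidenehept-6-enoate | C=C/C(COC(=O)/C=C/c1ccc(O[Si](C)(C)C(C)(C)C)cc1)=C/C[C@@H](CCC(C)=C)C(=C)C(=O)OC | intermediate
20 | methyl 2-[(2R,4aR,8aR)-8-({[(2E)-3-(4-{[tert-butyl(dimethyl)silyl]oxy}phenyl)prop-2-enoyl]oxy}methyl)-4a-methyl-1,2,3,4,4a,5,6,8a-octahydronaphthalen-2-yl]prop-2-enoate | C=C(C(=O)OC)[C@@H]1CC[C@@]2(C)CCC=C(COC(=O)/C=C/c3ccc(O[Si](C)(C)C(C)(C)C)cc3)[C@@H]2C1 | intermediate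
21 | methyl 2-[(2R,4aR,8aR)-8-({[(2E)-3-(4-hydroxyphenyl)prop-2-enoyl]oxy}methyl)-4a-methyl-1,2,3,4,4a,5,6,8a-octahydronaphthalen-2-yl]prop-2-enoate | C=C(C(=O)OC)[C@@H]1CC[C@@]2(C)CCC=C(COC(=O)/C=C/c3ccc(O)cc3)[C@@H]2C1 | target

**Step count**
Total step count: 13. Longest linear sequence: 10 (steps 1–8, 12, 13).

**Steps most likely to fail**

Step 12.
- In the coupling phase, transmetalation from the chelated zinc reagent may be slow. The dienylpalladium intermediate, whose metal is cis to C6, would then have time to insert the nearby acrylate olefin or to lose its geometry. Carbenoid-type methylene transfer from the zinc reagent to the isolated olefin is a further drain.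
- In the thermal phase, radical or bimolecular consumption of the acrylate, acid-promoted loss of the allylic ester, and weak trans/cis or C7-facial discrimination may erode the outcome.
- A [3,3] shift across C13=C11–C7–C6–C5=C4 would erase C7. It is uphill, because it trades the conjugated diene for a quaternary divinyl carbon, and is not expected to compete.
- Fallback (rings first, fragment union second): it sets out from 12, which is heated alone (PhMe, high dilution, BHT, about 200 °C). The bromine on C4 plays the same steric role as the CH2O group, and neither the coumarate nor any metal is exposed to heat. This should give methyl 2-[(2R,4aS,8aR)-8-bromo-4a-methyl-1,2,3,4,4a,5,6,8a-octahydronaphthalen-2-yl]prop-2-enoate F1. The rigid cyclic alkenyl bromide has no olefin geometry to lose and holds its equatorial acrylate out of reach. Negishi coupling at 23 °C with zinc reagent 18 (made from 17 as above) comes back to the route at 20.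

Step 8.
- Mono-selectivity may be lost through a second vinylation, and palladium-induced dehydrobromination towards an enyne or insertion into the wrong C–Br bond would spoil the diene geometry on which step 12 depends.
- Fallback (geometry set by a stabilised ylide instead of by site-selective coupling): it sets out from 9. The aldehyde reacts chemoselectively with 2-bromo-2-(triphenyl-λ5-phosphanylidene)acetaldehyde (Wittig reaction, warm PhMe), placing the formyl group trans to the chain. This gives methyl (3R)-3-[(2Z)-3-bromo-4-oxobut-2-en-1-yl]-2-methylidene-6-oxoheptanoate F2. Double methylenation of the enal and the methyl ketone in one operation with excess Zn/CH2Br2/TiCl4 comes back to the route at 12 and bypasses 10 and 11.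

Step 7.
- The low-valent Zn/Ti mixture may reductively debrominate the dibromo-olefin, the reagent may react slowly with the ester, or conversion of the enolisable methyl ketone may be incomplete.
- Fallback (two-stage addition/elimination instead of a metal carbenoid): it sets out from 10. Me3SiCH2MgCl/CeCl3 (THF, −78 °C) adds selectively to the ketone to give methyl (3R)-3-(3,3-dibromoprop-2-en-1-yl)-6-hydroxy-6-methyl-2-methylidene-7-(trimethylsilyl)heptanoate F3 (both C6 epimers are usable). Peterson elimination with aqueous HF in MeCN comes back to the route at 11.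

**Further compounds**
F1 | step 12 | methyl 2-[(2R,4aS,8aR)-8-bromo-4a-methyl-1,2,3,4,4a,5,6,8a-octahydronaphthalen-2-yl]prop-2-enoate | C=C(C(=O)OC)[C@@H]1CC[C@@]2(C)CCC=C(Br)[C@@H]2C1
F2 | step 8 | methyl (3R)-3-[(2Z)-3-bromo-4-oxobut-2-en-1-yl]-2-methylidene-6-oxoheptanoate | O=C/C(Br)=C/C[C@@H](CCC(C)=O)C(=C)C(=O)OC
F3 | step 7 | methyl (3R)-3-(3,3-dibromoprop-2-en-1-yl)-6-hydroxy-6-methyl-2-methylidene-7-(trimethylsilyl)heptanoate | BrC(Br)=CC[C@@H](CCC(C)(O)C[Si](C)(C)C)C(=C)C(=O)OC
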